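## Structural features

The target is a flavonol: a chromen-4-one in which the benzo ring (ring A) is fused to the γ-pyranone (ring C) through C4a–C8a, with a 3,4-dihydroxyphenyl ring (ring B) joined to C2 by a single bond. It has no stereocentre and no double-bond geometry to control, so the problem is one of regiochemistry and of telling six oxygen atoms apart. Ring A is substituted everywhere except C6: O1 on C8a, the acetate on C8, the methyl ether on C7 and a carbonyl-chelated hydroxyl on C5, so three different oxygen functions sit in a row on C7, C8 and C8a. The C8 aryl acetate is the most fragile group. It does not survive amines, alkoxides, organolithiums or hydrides, so it must be installed late and every later step must be neutral or weakly acidic. It cannot migrate, because both neighbours (the C7 methyl ether and O1) are capped. The ring B catechol and the 3-hydroxypyranone oxidise in air under base, and a 5-hydroxy-7,8-dioxygenated flavone can isomerise to the 5,6,7-pattern in hot strong acid, which also argues for a neutral last step. The real difficulty is to lay down the 5,7,8,8a oxygen pattern with O5 and O8 separately addressable, and to bring in the C3 hydroxyl without touching the acetate. The plan exploits the fact that C4 is a carbonyl carbon bonded only to C4a and C3. It can therefore come from carbon monoxide, with ring A entering as an iodocatechol (iodine on C4a, hydroxyl on C8a) and ring B as an arylacetylene whose sp carbons become C2 and C3.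

## Logic of the disconnections

18 to 17: the three benzylic C–O bonds at O5, O3' and O4' are cut. Benzyl is the one ether type that leaves under neutral, non-nucleophilic conditions, which the C8 acetate requires. The gain is that every phenol except O8 is masked by a single group removed in one operation. The demand is a hydrogenolysis in an aprotic medium that neither reduces C2=C3 nor cleaves the ester.

17 to 15 (through 16): the C3–O bond is cut. The carbon that becomes C3 is a terminal alkyne carbon at the ring-forming stage and can only carry hydrogen, so O3 has to arrive after ring C exists. C2=C3 is the most nucleophilic π bond in the molecule, so an electrophilic oxygen-atom donor should select it. The gain is a plain flavone as precursor. The demand is a neutral oxidant that spares the acetate, the benzyl ethers and the electron-rich rings, and an opening of 16 toward C2.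

15 to 14: the O8–acetyl bond is cut. 14 carries a single free hydroxyl, so the acylation needs no selectivity. It is placed before the oxidation because a free O8 para to O5 is a hydroquinone-type unit that an oxidant would attack.

14 to 8, 10 and 11 (through 12 and 13): C4a–C4, C4–C3 and O1–C2 are cut, which removes ring C and leaves two benzene derivatives and one carbon monoxide. The cut is made here because C4 has no other substituent. It also distinguishes the two hydroxyls of 8 automatically, since only the one ortho to the new acyl group can close the ring. The forward step must carbonylate before alkynylating, close a six-membered and not a five-membered ring, and tolerate a free catechol.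

8 to 7: the two O–CH2OMe bonds are cut. Both acetals fall together under mild acid that leaves the benzyl ether, the methyl ether and the C–I bond alone. The demand is acid mild enough to avoid protodeiodination of a very electron-rich aryl iodide.

7 to 5 (through 6): the C4a–I bond is cut. The iodine is placed by deprotonation and not by electrophilic substitution, because the two free ring positions of 5 are electronically similar, whereas only one of them is flanked by a chelating acetal oxygen. The demand is ring metalation faster than metalation of the benzylic CH2.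

5 to 4, 4 to 2 (through 3), 2 to 1: the O5–benzyl bond, then the C5–O bond (traced back to a formyl carbon), then the two acetal C–O bonds are cut. The formyl group of 1 marks the carbon that becomes C5, so the whole 5,7,8,8a pattern is read off a commercial benzaldehyde, with the methyl ether already on the correct oxygen. The demand is an aryl-migrating oxidation that works without a free phenol.

10 to 9: the alkyne carbon that becomes C3 is cut from the carbon that becomes C2, which reduces ring B to a commercial aldehyde. The demand is a one-carbon homologation under base mild enough for benzyl ethers.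

## Other disconnections considered

Alternative 1: The cut is C4a–C5, with ring A built last from a four-membered ring. The precursor is the cyclobutenone 1-{5-(benzyloxy)-6-[3,4-bis(benzyloxy)phenyl]-4-oxo-4H-pyran-2-yl}-2-methoxy-4-oxocyclobut-2-en-1-yl acetate A1. Heated in toluene, it would open by a four-electron electrocyclic reaction to a dienylketene. The ketene carbon would then bond to the neighbouring pyranone carbon in a six-electron closure, and tautomerisation would give 8-acetoxy-3-(benzyloxy)-2-[3,4-bis(benzyloxy)phenyl]-5-hydroxy-7-methoxychromen-4-one A2.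
- In favour: the para relation of O5 and O8 is built into the method. O8 is already acetylated, O5 is free and O3 is carried as a benzyl ether, so only one hydrogenolysis follows the key step. That is better than the three steps needed after step 7 here.
- In favour: the step is thermal, with no catalyst and no toxic gas, and is regiospecific by construction. On mechanism it is at least the equal of the chosen plan.
- Against: A1 needs a ring C pyranone metalated selectively at the future C8a in the presence of its own carbonyl. It also needs addition to the correct carbonyl of an unsymmetrical squarate-derived dione and acetylation of a hindered tertiary alkoxide.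
- Against: an acetoxy group directs outward rotation in the ring opening less strongly than a hydroxyl, so some of the material could open with the wrong geometry for closure.
- Comparison: the route to A1 is likely to be longer and less convergent than the route to 8 and 10. Structurally it is the more elegant answer to the O5/O8 problem.

Alternative 2: The cut is C4–C4a, with ring C closed by acylation of ring A. The precursor is (Z)-3-[2-(allyloxy)-5-(benzyloxy)-3-methoxyphenoxy]-3-[3,4-bis(benzyloxy)phenyl]prop-2-enoic acid A3. Trifluoroacetic anhydride would activate it as a mixed anhydride that attacks the only free position ortho to the aryloxy oxygen, giving 8-(allyloxy)-5-(benzyloxy)-2-[3,4-bis(benzyloxy)phenyl]-7-methoxychromen-4-one A4.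
- In favour: this is classical chemistry with no palladium, no pressurised CO and no iodination of ring A. The ring closure can occur at one carbon only, and that carbon is activated by three oxygens, so regiocontrol equals that of the chosen plan and the operation is simpler.
- Against: only the isomer with the acid cis to the aryloxy group can cyclise. The strongly acidic medium endangers benzyl ethers on electron-rich rings and the enol ether double bond.
- Against: O8 must be masked during the acylation, here as an allyl ether. That costs a selective mono-allylation of a catechol before the key step and a deallylation after it.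
- Comparison: four steps follow the key step (deallylation, acetylation, C3 oxidation, hydrogenolysis) against three here. The C3 oxygen is no easier to introduce, so on that point the two plans are equal.

Alternative 3: The cut is C5–C6, C7–C8 and C8–C8a, a benzannulation of ring A on a preformed pyranone. The precursor is pentacarbonyl[(benzyloxy){5-(benzyloxy)-6-[3,4-bis(benzyloxy)phenyl]-4-oxo-4H-pyran-3-yl}methylidene]chromium A5, a Cr(CO)5 carbene of zerovalent chromium. It would combine with methoxyacetylene A6 and one CO ligand; air oxidation then removes the metal and gives 3,5-bis(benzyloxy)-2-[3,4-bis(benzyloxy)phenyl]-8-hydroxy-7-methoxychromen-4-one A7.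
- In favour: A7 has the same O5-benzyl/O8-hydroxyl differentiation as 14 and already carries O3. Only acetylation and hydrogenolysis would follow, which is better than the chosen plan by one step and avoids the dioxirane oxidation.
- In favour: CO is used as a one-carbon unit here too (C8), so on that point the plans are equal.
- Against: A5 needs a pyranone metalated next to its carbonyl and an O-benzylation of the acyl chromate, and it uses stoichiometric chromium.
- Against: A6 is volatile and unstable. A terminal ynol ether is electronically biased, so insertion without CO uptake or the reversed orientation could compete with the sterically expected placement of the methoxy group next to the CO-derived carbon. The pyranone double bond is also an electron-poor alkenyl partner.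
- Comparison: the chosen plan reaches the same ring A pattern from two simple aromatic compounds with a catalytic metal. The alternative is shorter after the key step but longer and less certain before it.

Key step: step 7

Remark 1: an aldehyde with no free ortho or para hydroxyl does not undergo the alkaline H2O2 Dakin reaction, so the formyl-to-hydroxyl exchange on 2 is planned as a peracid Baeyer–Villiger oxidation followed by methanolysis of the formate.

Remark 2: the iodocatechol 8 is used with both hydroxyls free, because an ester on O8 would be aminolysed by Et2NH and an ether would cost two extra steps; the only refinement is that 8 is generated just before the coupling and handled under argon, since such electron-rich catechols oxidise in air.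

Remark 3 (assumption): 1, 9, 11, the diazophosphonate of step 6 and an acetone solution of dimethyldioxirane are taken as available.

## Route

Step 1
Reactants: 1 3,4-dihydroxy-5-methoxybenzaldehyde (5-hydroxyvanillin)
Product: 2 3-methoxy-4,5-bis(methoxymethoxy)benzaldehyde
Conditions: MOMCl, i-Pr2NEt, CH2Cl2, 0 °C to rt
Reagents that add atoms: chloromethyl methyl ether, COCCl
Why: O-alkylation of both phenols to methoxymethyl ethers; the acetals are stable to peracid, base and organolithium and later serve as the directing groups for ring metalation.

Step 2
Reactants: 2 3-methoxy-4,5-bis(methoxymethoxy)benzaldehyde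
Product: 4 3-methoxy-4,5-bis(methoxymethoxy)phenol, via aryl formate 3 (not isolated)
Conditions: mCPBA, CH2Cl2, 0 °C to rt; aq. NaHCO3 wash; then K2CO3 (cat.), MeOH, rt
Reagents that add atoms: 3-chloroperoxybenzoic acid, O=C(OO)c1cccc(Cl)c1
Why: Baeyer–Villiger (Dakin-type) oxidation of an electron-rich benzaldehyde, in which the para-alkoxyaryl group migrates in preference to hydride to give formate 3; mild methanolysis then frees the phenol.

Step 3
Reactants: 4 3-methoxy-4,5-bis(methoxymethoxy)phenol
Product: 5 5-(benzyloxy)-1-methoxy-2,3-bis(methoxymethoxy)benzene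
Conditions: BnBr, K2CO3, DMF, rt
Reagents that add atoms: benzyl bromide, BrCc1ccccc1
Why: Williamson ether synthesis on the only free phenol; benzyl is chosen for the future O5 because it survives organolithium, acid and amine and leaves by hydrogenolysis at the end.

Step 4
Reactants: 5 5-(benzyloxy)-1-methoxy-2,3-bis(methoxymethoxy)benzene
Product: 7 1-(benzyloxy)-2-iodo-5-methoxy-3,4-bis(methoxymethoxy)benzene, via aryllithium 6 (not isolated)
Conditions: n-BuLi (1.2 equiv), THF, −40 to 0 °C; then I2, THF, −78 °C to rt; aq. Na2S2O3
Reagents that add atoms: iodine, II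
Why: Directed ortho-metalation; the ring C–H between the benzyloxy group and the chelating methoxymethoxy group is the most activated one (the other free position is flanked only by the weaker methoxy director), and iodinolysis of 6 fixes iodine on the future C4a; low temperature keeps the benzylic CH2 from being metalated.

Step 5
Reactants: 7 1-(benzyloxy)-2-iodo-5-methoxy-3,4-bis(methoxymethoxy)benzene
Product: 8 4-(benzyloxy)-3-iodo-6-methoxybenzene-1,2-diol
Conditions: HCl (1.25 M in MeOH), rt to 40 °C, Ar; used at once
Reagents that add atoms: none
Why: Acid-catalysed acetal methanolysis of both methoxymethyl ethers; the benzyl ether, methyl ether and aryl iodide are stable to dilute methanolic HCl.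

Step 6
Reactants: 9 3,4-bis(benzyloxy)benzaldehyde
Product: 10 4-ethynyl-1,2-bis(benzyloxy)benzene
Conditions: dimethyl (1-diazo-2-oxopropyl)phosphonate, K2CO3, MeOH–THF, rt
Reagents that add atoms: dimethyl (1-diazo-2-oxopropyl)phosphonate, CC(=O)C(=[N+]=[N-])P(=O)(OC)OC
Why: Seyferth–Gilbert homologation in the Ohira–Bestmann variant; the diazophosphonate anion released by methanolysis condenses with the aldehyde, and the diazoalkene loses N2 with a 1,2-shift to the terminal alkyne under conditions to which benzyl ethers are inert.

Step 7
Reactants: 8 4-(benzyloxy)-3-iodo-6-methoxybenzene-1,2-diol; 10 4-ethynyl-1,2-bis(benzyloxy)benzene; 11 carbon monoxide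
Product: 14 5-(benzyloxy)-2-[3,4-bis(benzyloxy)phenyl]-8-hydroxy-7-methoxychromen-4-one, via ynone 12 (not isolated), via enaminone 13 (not isolated)
Conditions: PdCl2(PPh3)2 (5 mol %), CO (5 atm), Et2NH, 80 °C, degassed, no copper salt
Reagents that add atoms: none
Why: PdCl2(PPh3)2 is reduced in the flask to zerovalent palladium, which inserts into the C4a–I bond of 8; CO (11) then inserts to give an aroylpalladium iodide, the acetylide formed from 10 and Et2NH is transferred to palladium, and reductive elimination gives ynone 12 (bonds C4a–C4 and C4–C3). Et2NH adds to 12 in the conjugate sense to give enaminone 13, whose β-carbon (C2) is attacked by the C8a hydroxyl; loss of Et2NH forms O1–C2 and closes ring C as a six-membered ring by 6-endo-trig addition–elimination. The closest known reaction type is the palladium-catalysed carbonylative annulation of 2-iodophenols with terminal alkynes to flavones in a secondary amine. No stereocentre is formed. Carbonylation must precede alkynyl transfer (otherwise a diarylalkyne and then a benzofuran would result); the CO pressure, the absence of a copper salt and the fast CO insertion of an electron-rich arylpalladium should secure this. Flavone must win over aurone; the enaminone secures this, because its α-carbon is nucleophilic and only C2 is electrophilic. Only the C8a hydroxyl is ortho to the new acyl group, the C8 hydroxyl is meta to it and cannot reach C2, and O5 is blocked as its benzyl ether, so a single flavone is possible and the 8-hydroxyl emerges free. Capture of the aroylpalladium by Et2NH to give an amide is the main competing path, and a slight excess of 10 should keep alkynyl transfer ahead of it.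

Step 8
Reactants: 14 5-(benzyloxy)-2-[3,4-bis(benzyloxy)phenyl]-8-hydroxy-7-methoxychromen-4-one
Product: 15 5-(benzyloxy)-2-[3,4-bis(benzyloxy)phenyl]-7-methoxy-4-oxo-4H-chromen-8-yl acetate
Conditions: Ac2O, pyridine, DMAP (cat.), CH2Cl2, 0 °C to rt
Reagents that add atoms: acetic anhydride, CC(=O)OC(C)=O
Why: DMAP-catalysed acylation of the only hydroxyl in 14; it precedes the oxidation so that the hydroquinone-like O5/O8 pair is deactivated.

Step 9
Reactants: 15 5-(benzyloxy)-2-[3,4-bis(benzyloxy)phenyl]-7-methoxy-4-oxo-4H-chromen-8-yl acetate
Product: 17 5-(benzyloxy)-2-[3,4-bis(benzyloxy)phenyl]-3-hydroxy-7-methoxy-4-oxo-4H-chromen-8-yl acetate, via epoxide 16 (not isolated)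
Conditions: DMDO (acetone solution), CH2Cl2, 0 °C; then TsOH·H2O (cat.), CH2Cl2, rt
Reagents that add atoms: dimethyldioxirane, CC1(C)OO1
Why: Electrophilic epoxidation of the enol-ether-like C2=C3 bond by the neutral dioxirane, then acid-catalysed opening of 16 at C2 (cation stabilised by O1 and ring B) and loss of H3 to the 3-hydroxyflavone; the medium is neutral to weakly acidic so the acetate stays, and the two racemic centres of 16 vanish on opening.

Step 10
Reactants: 17 5-(benzyloxy)-2-[3,4-bis(benzyloxy)phenyl]-3-hydroxy-7-methoxy-4-oxo-4H-chromen-8-yl acetate
Product: 18 2-(3,4-dihydroxyphenyl)-3,5-dihydroxy-7-methoxy-4-oxo-4H-chromen-8-yl acetate (gossypetin 7-methyl ether 8-acetate)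
Conditions: H2 (1 atm), 10% Pd/C, EtOAc–THF, rt
Reagents that add atoms: none
Why: Catalytic hydrogenolysis of the three benzyl ethers under neutral conditions in an aprotic solvent, so the aryl acetate is neither cleaved nor transesterified and the conjugated, fully substituted C2=C3 bond is not reduced.

## Compound list

1 | 3,4-dihydroxy-5-methoxybenzaldehyde (5-hydroxyvanillin) | COc1cc(C=O)cc(O)c1O | starting material
2 | 3-methoxy-4,5-bis(methoxymethoxy)benzaldehyde | COCOc1cc(C=O)cc(OC)c1OCOC | intermediate
3 | 3-methoxy-4,5-bis(methoxymethoxy)phenyl formate (formed in the flask, not isolated) | COCOc1cc(OC=O)cc(OC)c1OCOC | intermediate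
4 | 3-methoxy-4,5-bis(methoxymethoxy)phenol | COCOc1cc(O)cc(OC)c1OCOC | intermediate
5 | 5-(benzyloxy)-1-methoxy-2,3-bis(methoxymethoxy)benzene | COCOc1cc(OCc2ccccc2)cc(OC)c1OCOC | intermediate
6 | [2-(benzyloxy)-4-methoxy-5,6-bis(methoxymethoxy)phenyl]lithium (formed in the flask, not isolated) | [Li]c1c(OCc2ccccc2)cc(OC)c(OCOC)c1OCOC | intermediate
7 | 1-(benzyloxy)-2-iodo-5-methoxy-3,4-bis(methoxymethoxy)benzene | COCOc1c(I)c(OCc2ccccc2)cc(OC)c1OCOC | intermediate
8 | 4-(benzyloxy)-3-iodo-6-methoxybenzene-1,2-diol | COc1cc(OCc2ccccc2)c(I)c(O)c1O | intermediate
9 | 3,4-bis(benzyloxy)benzaldehyde | O=Cc1ccc(OCc2ccccc2)c(OCc2ccccc2)c1 | starting material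
10 | 4-ethynyl-1,2-bis(benzyloxy)benzene | C#Cc1ccc(OCc2ccccc2)c(OCc2ccccc2)c1 | intermediate
11 | carbon monoxide | [C-]#[O+] | starting material
12 | 1-[6-(benzyloxy)-2,3-dihydroxy-4-methoxyphenyl]-3-[3,4-bis(benzyloxy)phenyl]prop-2-yn-1-one (formed in the flask, not isolated) | COc1cc(OCc2ccccc2)c(C(=O)C#Cc2ccc(OCc3ccccc3)c(OCc3ccccc3)c2)c(O)c1O | intermediate
13 | (E)-1-[6-(benzyloxy)-2,3-dihydroxy-4-methoxyphenyl]-3-[3,4-bis(benzyloxy)phenyl]-3-(diethylamino)prop-2-en-1-one (formed in the flask, not isolated; the push-pull double bond isomerises readily and its geometry does not affect the closure) | CCN(CC)/C(=C/C(=O)c1c(O)c(O)c(OC)cc1OCc1ccccc1)c1ccc(OCc2ccccc2)c(OCc2ccccc2)c1 | intermediate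
14 | 5-(benzyloxy)-2-[3,4-bis(benzyloxy)phenyl]-8-hydroxy-7-methoxychromen-4-one | COc1cc(OCc2ccccc2)c2c(=O)cc(-c3ccc(OCc4ccccc4)c(OCc4ccccc4)c3)oc2c1O | intermediate
15 | 5-(benzyloxy)-2-[3,4-bis(benzyloxy)phenyl]-7-methoxy-4-oxo-4H-chromen-8-yl acetate | COc1cc(OCc2ccccc2)c2c(=O)cc(-c3ccc(OCc4ccccc4)c(OCc4ccccc4)c3)oc2c1OC(C)=O | intermediate
16 | racemic 8-acetoxy-5-(benzyloxy)-2-[3,4-bis(benzyloxy)phenyl]-2,3-epoxy-7-methoxy-2,3-dihydrochromen-4-one (flavone 2,3-epoxide, cis ring fusion, one enantiomer drawn; formed in the flask, not isolated) | COc1cc(OCc2ccccc2)c2C(=O)[C@H]3O[C@@]3(c3ccc(OCc4ccccc4)c(OCc4ccccc4)c3)Oc2c1OC(C)=O | intermediate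
17 | 5-(benzyloxy)-2-[3,4-bis(benzyloxy)phenyl]-3-hydroxy-7-methoxy-4-oxo-4H-chromen-8-yl acetate | COc1cc(OCc2ccccc2)c2c(=O)c(O)c(-c3ccc(OCc4ccccc4)c(OCc4ccccc4)c3)oc2c1OC(C)=O | intermediate
18 | 2-(3,4-dihydroxyphenyl)-3,5-dihydroxy-7-methoxy-4-oxo-4H-chromen-8-yl acetate (gossypetin 7-methyl ether 8-acetate) | COc1cc(O)c2c(=O)c(O)c(-c3ccc(O)c(O)c3)oc2c1OC(C)=O | target

## Step count and least certain steps

Total step count: 10. Longest linear sequence: 9 steps (steps 1 to 5 and 7 to 10); step 6 is the one-step branch to 10.

**Step 7 (key step).** Oxidative addition into a doubly ortho-substituted, very electron-rich aryl iodide (partly present as its phenoxide) may be slow. Precipitation of palladium metal, capture of the aroylpalladium by Et2NH to give an amide, coupling without CO uptake, or oxidation of the free catechol by traces of air could then take over.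

Fallback (sets out from 7 and 10, returns at 12 and through it at 14):
- Iodine–lithium exchange on 7 (n-BuLi, THF, −78 °C) regenerates 6 as a single regioisomer.
- 10 is deprotonated with n-BuLi and acylated with N-methoxy-N-methylcarbamoyl chloride to the alkynyl Weinreb amide 3-[3,4-bis(benzyloxy)phenyl]-N-methoxy-N-methylprop-2-ynamide F1.
- Addition of 6 to F1 and aqueous work-up should give the protected ynone 1-[2-(benzyloxy)-4-methoxy-5,6-bis(methoxymethoxy)phenyl]-3-[3,4-bis(benzyloxy)phenyl]prop-2-yn-1-one F2.
- Methanolic HCl removes both acetals to give 12, and brief treatment with Et2NH closes ring C through 13 to 14.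
- No palladium and no CO gas are needed; C4 then comes from the carbamoyl chloride.

**Step 4.** The benzylic CH2 of the benzyl ether may be metalated in competition with the ring, followed by Wittig rearrangement. Site selectivity between the two doubly flanked ring positions may also be incomplete, because the methoxy group is a director too.

Fallback (sets out from 1, returns at 7):
- Electrophilic iodination of 1 with ICl in pyridine–dioxane is expected ortho to the C3 hydroxyl and para to the methoxy group, by analogy with the known C2 iodination of 3-hydroxy-4-methoxybenzaldehyde. It would give 2-iodo-3,4-dihydroxy-5-methoxybenzaldehyde F3.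
- Bis-acetal formation as in step 1 gives 2-iodo-5-methoxy-3,4-bis(methoxymethoxy)benzaldehyde F4.
- Baeyer–Villiger oxidation as in step 2 (buffered with NaHCO3 and kept at 0 °C to spare the aryl iodide) passes through 2-iodo-5-methoxy-3,4-bis(methoxymethoxy)phenyl formate F5 to 2-iodo-5-methoxy-3,4-bis(methoxymethoxy)phenol F6.
- Benzylation as in step 3 gives 7.
- This route uses no organolithium and has no benzyl ether present when the iodine is placed.

**Step 9.** Over-oxidation may occur: attack of the dioxirane on the electron-rich rings or on the benzylic C–H bonds of the ethers. The epoxide may also decompose by paths other than opening toward C2.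

Fallback (sets out from 14, returns at 18). The C3 oxygen is introduced by anion chemistry before any acetate is present:
- 14 is protected (MOMCl, i-Pr2NEt) as 5-(benzyloxy)-2-[3,4-bis(benzyloxy)phenyl]-7-methoxy-8-(methoxymethoxy)chromen-4-one F7.
- C3 is lithiated with LiN(i-Pr)2 in THF at −78 °C, trapped with B(OMe)3 and oxidised with H2O2–AcOH to 5-(benzyloxy)-2-[3,4-bis(benzyloxy)phenyl]-3-hydroxy-7-methoxy-8-(methoxymethoxy)chromen-4-one F8.
- Benzylation (BnBr, K2CO3, DMF) gives 3,5-bis(benzyloxy)-2-[3,4-bis(benzyloxy)phenyl]-7-methoxy-8-(methoxymethoxy)chromen-4-one F9.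
- Methanolic HCl frees 3,5-bis(benzyloxy)-2-[3,4-bis(benzyloxy)phenyl]-8-hydroxy-7-methoxychromen-4-one F10 (the same structure as A7).
- Acetylation as in step 8 gives 3,5-bis(benzyloxy)-2-[3,4-bis(benzyloxy)phenyl]-7-methoxy-4-oxo-4H-chromen-8-yl acetate F11.
- Hydrogenolysis as in step 10 removes four benzyl groups to give 18.

**Step 10.** Debenzylation may stall at the hindered, carbonyl-flanked O5 ether, or through catalyst poisoning by traces of iodide carried from earlier steps or adsorption of the polyphenol on the support. Forcing the reaction could begin to cleave the acetate.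

Fallback (sets out from 17, returns at 18): non-reductive Lewis-acid debenzylation with BCl3 and pentamethylbenzene as cation scavenger in CH2Cl2 at −78 °C. Aryl esters and unactivated aryl methyl ethers are expected to tolerate these conditions. No new isolated compound arises.

## Further compounds

F1 | step 7 | 3-[3,4-bis(benzyloxy)phenyl]-N-methoxy-N-methylprop-2-ynamide | CON(C)C(=O)C#Cc1ccc(OCc2ccccc2)c(OCc2ccccc2)c1
F2 | step 7 | 1-[2-(benzyloxy)-4-methoxy-5,6-bis(methoxymethoxy)phenyl]-3-[3,4-bis(benzyloxy)phenyl]prop-2-yn-1-one | COCOc1c(C(=O)C#Cc2ccc(OCc3ccccc3)c(OCc3ccccc3)c2)c(OCc2ccccc2)cc(OC)c1OCOC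
F3 | step 4 | 2-iodo-3,4-dihydroxy-5-methoxybenzaldehyde | COc1cc(C=O)c(I)c(O)c1O
F4 | step 4 | 2-iodo-5-methoxy-3,4-bis(methoxymethoxy)benzaldehyde | COCOc1c(I)c(C=O)cc(OC)c1OCOC
F5 | step 4 | 2-iodo-5-methoxy-3,4-bis(methoxymethoxy)phenyl formate | COCOc1c(I)c(OC=O)cc(OC)c1OCOC
F6 | step 4 | 2-iodo-5-methoxy-3,4-bis(methoxymethoxy)phenol | COCOc1c(I)c(O)cc(OC)c1OCOC
F7 | step 9 | 5-(benzyloxy)-2-[3,4-bis(benzyloxy)phenyl]-7-methoxy-8-(methoxymethoxy)chromen-4-one | COCOc1c(OC)cc(OCc2ccccc2)c2c(=O)cc(-c3ccc(OCc4ccccc4)c(OCc4ccccc4)c3)oc12
F8 | step 9 | 5-(benzyloxy)-2-[3,4-bis(benzyloxy)phenyl]-3-hydroxy-7-methoxy-8-(methoxymethoxy)chromen-4-one | COCOc1c(OC)cc(OCc2ccccc2)c2c(=O)c(O)c(-c3ccc(OCc4ccccc4)c(OCc4ccccc4)c3)oc12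
F9 | step 9 | 3,5-bis(benzyloxy)-2-[3,4-bis(benzyloxy)phenyl]-7-methoxy-8-(methoxymethoxy)chromen-4-one | COCOc1c(OC)cc(OCc2ccccc2)c2c(=O)c(OCc3ccccc3)c(-c3ccc(OCc4ccccc4)c(OCc4ccccc4)c3)oc12
F10 | step 9 | 3,5-bis(benzyloxy)-2-[3,4-bis(benzyloxy)phenyl]-8-hydroxy-7-methoxychromen-4-one | COc1cc(OCc2ccccc2)c2c(=O)c(OCc3ccccc3)c(-c3ccc(OCc4ccccc4)c(OCc4ccccc4)c3)oc2c1O
F11 | step 9 | 3,5-bis(benzyloxy)-2-[3,4-bis(benzyloxy)phenyl]-7-methoxy-4-oxo-4H-chromen-8-yl acetate | COc1cc(OCc2ccccc2)c2c(=O)c(OCc3ccccc3)c(-c3ccc(OCc4ccccc4)c(OCc4ccccc4)c3)oc2c1OC(C)=O
F0 | step 10 | none | none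
A1 | alternative 1 | 1-{5-(benzyloxy)-6-[3,4-bis(benzyloxy)phenyl]-4-oxo-4H-pyran-2-yl}-2-methoxy-4-oxocyclobut-2-en-1-yl acetate (racemic) | COC1=CC(=O)C1(OC(C)=O)c1cc(=O)c(OCc2ccccc2)c(-c2ccc(OCc3ccccc3)c(OCc3ccccc3)c2)o1
A2 | alternative 1 | 8-acetoxy-3-(benzyloxy)-2-[3,4-bis(benzyloxy)phenyl]-5-hydroxy-7-methoxychromen-4-one | COc1cc(O)c2c(=O)c(OCc3ccccc3)c(-c3ccc(OCc4ccccc4)c(OCc4ccccc4)c3)oc2c1OC(C)=O
A3 | alternative 2 | (Z)-3-[2-(allyloxy)-5-(benzyloxy)-3-methoxyphenoxy]-3-[3,4-bis(benzyloxy)phenyl]prop-2-enoic acid | C=CCOc1c(OC)cc(OCc2ccccc2)cc1O/C(=C\C(=O)O)c1ccc(OCc2ccccc2)c(OCc2ccccc2)c1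
A4 | alternative 2 | 8-(allyloxy)-5-(benzyloxy)-2-[3,4-bis(benzyloxy)phenyl]-7-methoxychromen-4-one | C=CCOc1c(OC)cc(OCc2ccccc2)c2c(=O)cc(-c3ccc(OCc4ccccc4)c(OCc4ccccc4)c3)oc12
A5 | alternative 3 | pentacarbonyl[(benzyloxy){5-(benzyloxy)-6-[3,4-bis(benzyloxy)phenyl]-4-oxo-4H-pyran-3-yl}methylidene]chromium | O=C=[Cr](=C=O)(=C=O)(=C=O)(=C=O)=C(OCc1ccccc1)c1coc(-c2ccc(OCc3ccccc3)c(OCc3ccccc3)c2)c(OCc2ccccc2)c1=O
A6 | alternative 3 | methoxyacetylene (methoxyethyne) | COC#C
A7 | alternative 3 | 3,5-bis(benzyloxy)-2-[3,4-bis(benzyloxy)phenyl]-8-hydroxy-7-methoxychromen-4-one | COc1cc(OCc2ccccc2)c2c(=O)c(OCc3ccccc3)c(-c3ccc(OCc4ccccc4)c(OCc4ccccc4)c3)oc2c1O
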